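**Strategy.** The plan cuts the pyran ring of the upper 3,4-diarylchroman at C3–C4 and O1–C2. There C4 is a diarylmethine carbon ortho to the phenolic O1 of ring A (O1–C8a–C4a–C4), the latent form of an ortho-quinone methide, and C2–C3, with the dimethoxyphenyl ring B on C3, is a β-aryl enol ether. One chiral phosphoric acid catalysed oxa-[4+2] cycloaddition makes both bonds, closes the ring and sets the trans C3/C4 centres. Its precursors are an ortho-hydroxy diarylmethanol that already carries the enantiopure lower chroman (Evans benzylation, Mitsunobu closure) and a geometrically pure (E)-enol ether. Acetal reduction and hydrogenolysis finish the synthesis.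

Key step: step 16

Remarks on the chemistry:
- "Upper chroman" is the 3,4-diaryl one (O1, C2, C3, C4, benzo ring A). Ring B is the 2-oxygenated 4,5-dimethoxyphenyl group on C3, ring C the aryl group on C4, and "lower chroman" the (3R)-chroman attached to ring C. "Chroman" means 3,4-dihydro-2H-chromene.
- The target is (3R,4S) in the upper chroman (aryl groups trans) and (3R) in the lower one.
- The phosphoric acid is defined as the enantiomer that opens the face of the methide carbon leading to (4S). Because the lower chroman is already (R), the two catalyst enantiomers would give diastereomers, so the sense can be checked directly.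
- The enol ether carries ethoxy, not methoxy, because the (E)-ethoxyvinyl boronate is sold as the pure E isomer; this alkoxy group is a spectator removed in step 17.

**Route**

Step 1
Reactants: 1 2-hydroxy-4-methoxybenzaldehyde
Product: 2 5-bromo-2-hydroxy-4-methoxybenzaldehyde
Conditions: Br2 (1.0 equiv), CH2Cl2, 0 °C to rt
Reagents that add atoms: bromine, BrBr
Why: Electrophilic aromatic bromination should occur at C5, which is para to the phenol, ortho to the methoxy group and less hindered than C3, placing the halogen where the aryllithium is needed later.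

Step 2
Reactants: 2 5-bromo-2-hydroxy-4-methoxybenzaldehyde
Product: 3 2-(benzyloxy)-5-bromo-4-methoxybenzaldehyde
Conditions: BnBr, K2CO3, DMF, 60 °C
Reagents that add atoms: benzyl bromide, BrCc1ccccc1
Why: Williamson ether synthesis on the phenoxide gives a benzyl ether that survives all later steps and falls in the final hydrogenolysis.

Step 3
Reactants: 3 2-(benzyloxy)-5-bromo-4-methoxybenzaldehyde
Product: 5 [2-(benzyloxy)-5-bromo-4-methoxyphenyl]acetonitrile, via tosylvinyl formamide 4 (not isolated)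
Conditions: TosMIC, KOtBu, DME, −40 °C; then MeOH, reflux
Reagents that add atoms: p-toluenesulfonylmethyl isocyanide (TosMIC), [C-]#[N+]CS(=O)(=O)c1ccc(C)cc1
Why: Van Leusen reductive cyanation, in which the TosMIC anion adds to the aldehyde, the oxazoline opens to the N-formyl tosyl enamine, and methanolysis with loss of sulfinate leaves the one-carbon homologated nitrile without touching the aryl bromide or the benzyl ether.

Step 4
Reactants: 5 [2-(benzyloxy)-5-bromo-4-methoxyphenyl]acetonitrile
Product: 6 [2-(benzyloxy)-5-bromo-4-methoxyphenyl]acetic acid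
Conditions: KOH, EtOH/H2O, reflux; then aq. HCl
Reagents that add atoms: water, O
Why: Base hydrolysis of the nitrile through the primary amide should be clean because no other group in the molecule is base-labile.

Step 5
Reactants: 6 [2-(benzyloxy)-5-bromo-4-methoxyphenyl]acetic acid; 7 (4R)-4-benzyl-1,3-oxazolidin-2-one
Product: 9 (4R)-4-benzyl-3-{[2-(benzyloxy)-5-bromo-4-methoxyphenyl]acetyl}-1,3-oxazolidin-2-one, via mixed pivalic anhydride 8 (not isolated)
Conditions: PivCl, Et3N, THF, −20 °C; then 7, LiCl, rt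
Reagents that add atoms: none
Why: N-acylation of the oxazolidinone through the mixed anhydride should occur at the less hindered arylacetyl carbonyl and installs the auxiliary without strong base.

Step 6
Reactants: 10 4-(benzyloxy)-2-hydroxybenzaldehyde
Product: 11 4-(benzyloxy)-2-(methoxymethoxy)benzaldehyde
Conditions: MOMCl, i-Pr2NEt, CH2Cl2, 0 °C to rt
Reagents that add atoms: chloromethyl methyl ether, COCCl
Why: Alkylation of the phenol gives a MOM acetal that is stable to hydride, enolate and base and is removed by acid without touching benzyl ethers.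

Step 7
Reactants: 11 4-(benzyloxy)-2-(methoxymethoxy)benzaldehyde
Product: 12 [4-(benzyloxy)-2-(methoxymethoxy)phenyl]methanol
Conditions: NaBH4, MeOH/THF, 0 °C
Reagents that add atoms: none
Why: Borohydride reduction of the aldehyde is chemoselective and leaves both ethers intact.

Step 8
Reactants: 12 [4-(benzyloxy)-2-(methoxymethoxy)phenyl]methanol
Product: 13 4-(benzyloxy)-1-(bromomethyl)-2-(methoxymethoxy)benzene
Conditions: CBr4, PPh3, CH2Cl2, 0 °C; used at once
Reagents that add atoms: carbon tetrabromide, BrC(Br)(Br)Br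
Why: The Appel reaction converts the benzylic alcohol into the bromide under nearly neutral conditions that spare the acid-labile MOM group.

Step 9
Reactants: 9 (4R)-4-benzyl-3-{[2-(benzyloxy)-5-bromo-4-methoxyphenyl]acetyl}-1,3-oxazolidin-2-one; 13 4-(benzyloxy)-1-(bromomethyl)-2-(methoxymethoxy)benzene
Product: 15 (4R)-4-benzyl-3-{(2R)-2-[2-(benzyloxy)-5-bromo-4-methoxyphenyl]-3-[4-(benzyloxy)-2-(methoxymethoxy)phenyl]propanoyl}-1,3-oxazolidin-2-one, via sodium Z-enolate 14 (not isolated)
Conditions: NaN(SiMe3)2, THF, −78 °C; then 13, −78 to −40 °C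
Reagents that add atoms: none
Why: Evans asymmetric alkylation, in which the chelated Z-enolate is attacked by the reactive benzylic bromide on the face away from the 4-benzyl group of the (R)-auxiliary, sets the (R) centre that becomes C3 of the lower chroman.

Step 10
Reactants: 15 (4R)-4-benzyl-3-{(2R)-2-[2-(benzyloxy)-5-bromo-4-methoxyphenyl]-3-[4-(benzyloxy)-2-(methoxymethoxy)phenyl]propanoyl}-1,3-oxazolidin-2-one
Product: 17 5-(benzyloxy)-2-{(2R)-2-[2-(benzyloxy)-5-bromo-4-methoxyphenyl]-3-hydroxypropyl}phenol, via MOM-protected alcohol 16 (not isolated)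
Conditions: LiBH4, MeOH (1 equiv), THF, 0 °C; then aq. HCl, MeOH, 45 °C
Reagents that add atoms: none
Why: Reductive cleavage of the imide at the exocyclic carbonyl by LiBH4 gives the primary alcohol and releases the auxiliary, and acid methanolysis of the MOM acetal in the same flask frees the phenol, the stereocentre being no longer enolisable once the carbonyl is reduced.

Step 11
Reactants: 17 5-(benzyloxy)-2-{(2R)-2-[2-(benzyloxy)-5-bromo-4-methoxyphenyl]-3-hydroxypropyl}phenol
Product: 18 (3R)-7-(benzyloxy)-3-[2-(benzyloxy)-5-bromo-4-methoxyphenyl]chroman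
Conditions: PPh3, DIAD, THF, 0 °C to rt
Reagents that add atoms: none
Why: Intramolecular Mitsunobu etherification (6-exo-tet displacement of the activated primary alcohol by the phenol) closes the lower chroman without touching the adjacent stereocentre.

Step 12
Reactants: 18 (3R)-7-(benzyloxy)-3-[2-(benzyloxy)-5-bromo-4-methoxyphenyl]chroman; 10 4-(benzyloxy)-2-hydroxybenzaldehyde
Product: 21 [4-(benzyloxy)-2-hydroxyphenyl]{4-(benzyloxy)-5-[(3R)-7-(benzyloxy)chroman-3-yl]-2-methoxyphenyl}methanol (both carbinol epimers), via sodium phenolate 19 (not isolated), via aryllithium 20 (not isolated)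
Conditions: 10, NaH, THF, 0 °C (separate flask); 18, n-BuLi, THF, −78 °C; combine, −78 to 0 °C; aq. NH4Cl
Reagents that add atoms: none
Why: Bromine–lithium exchange followed by 1,2-addition to the aldehyde forms the congested aryl–C4 bond as a carbinol; the aldehyde is supplied as its preformed phenolate so that the free hydroxyl cannot quench the valuable aryllithium, and both carbinol epimers serve because this carbon becomes planar in step 16.

Step 13
Reactants: 22 3,4-dimethoxyphenol
Product: 23 4-(benzyloxy)-1,2-dimethoxybenzene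
Conditions: BnBr, K2CO3, DMF, 60 °C
Reagents that add atoms: benzyl bromide, BrCc1ccccc1
Why: Williamson ether synthesis protects the phenol before halogenation, which avoids oxidation of the electron-rich phenol.

Step 14
Reactants: 23 4-(benzyloxy)-1,2-dimethoxybenzene
Product: 24 1-(benzyloxy)-2-bromo-4,5-dimethoxybenzene
Conditions: NBS, MeCN, 0 °C to rt
Reagents that add atoms: N-bromosuccinimide, O=C1CCC(=O)N1Br
Why: Electrophilic aromatic bromination should go to the one position that is ortho to the benzyloxy group and para to a methoxy group, since it is activated by both and is unhindered.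

Step 15
Reactants: 24 1-(benzyloxy)-2-bromo-4,5-dimethoxybenzene; 25 (E)-2-(2-ethoxyvinyl)-4,4,5,5-tetramethyl-1,3,2-dioxaborolane
Product: 26 (E)-1-(benzyloxy)-2-(2-ethoxyvinyl)-4,5-dimethoxybenzene
Conditions: Pd(OAc)2 (3 mol %), SPhos (6 mol %), K3PO4, dioxane/H2O, 80 °C
Reagents that add atoms: none
Why: Suzuki–Miyaura coupling transfers the vinyl group with retention of its geometry, so only the E enol ether should form, whereas a Wittig methoxymethylenation of the corresponding aldehyde would give an E/Z mixture and put the trans selectivity of step 16 at risk.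

Step 16
Reactants: 21 [4-(benzyloxy)-2-hydroxyphenyl]{4-(benzyloxy)-5-[(3R)-7-(benzyloxy)chroman-3-yl]-2-methoxyphenyl}methanol; 26 (E)-1-(benzyloxy)-2-(2-ethoxyvinyl)-4,5-dimethoxybenzene
Product: 28 (3R,4S)-7-(benzyloxy)-4-{4-(benzyloxy)-5-[(3R)-7-(benzyloxy)chroman-3-yl]-2-methoxyphenyl}-3-[2-(benzyloxy)-4,5-dimethoxyphenyl]-2-ethoxychroman (both C2 epimers), via ortho-quinone methide 27 (not isolated)
Conditions: 3,3'-bis(2,4,6-triisopropylphenyl)-1,1'-binaphthyl-2,2'-diyl hydrogen phosphate (10 mol %, the enantiomer that delivers 28), 4 Å molecular sieves, toluene, 0 °C; 26 in excess (1.5 equiv)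
Reagents that add atoms: none
Why: The phosphoric acid dehydrates either carbinol epimer to the hydrogen-bonded ortho-quinone methide 27, whose exocyclic carbon is attacked by the nucleophilic β-carbon of the enol ether while the ring A oxygen closes on the developing oxocarbenium carbon; this is an asynchronous inverse-electron-demand oxa-Diels–Alder reaction of the kind known for chiral phosphoric acids, ortho-hydroxybenzhydrols and enol ethers or styrenes. The pyran ring is closed by the [4+2] cycloaddition itself (C3–C4 first, then O1–C2, which in the stepwise limit is a 6-exo-trig capture of the oxocarbenium ion by the phenolate). C4 is set by the chiral phosphate, which stays bound to the methide oxygen and leaves one face of the methide carbon open, to give (4S) with the chosen enantiomer of the acid. C3 is set relative to C4 by the E geometry of the enol ether together with an endo ethoxy group, which places the two aryl groups trans, while C2 is an acetal carbon that is erased in step 17. The step needs regioselectivity (β-carbon to methide carbon, secured by the polarity of both partners), chemoselectivity against Friedel–Crafts attack by the benzyloxy arenes and against hydrolysis of the enol ether (secured by the higher nucleophilicity of the enol ether, its excess and the sieves), and catalyst control over the remote (R) centre of the lower chroman, which is too far away to compete.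

Step 17
Reactants: 28 (3R,4S)-7-(benzyloxy)-4-{4-(benzyloxy)-5-[(3R)-7-(benzyloxy)chroman-3-yl]-2-methoxyphenyl}-3-[2-(benzyloxy)-4,5-dimethoxyphenyl]-2-ethoxychroman
Product: 29 (3R,4S)-7-(benzyloxy)-4-{4-(benzyloxy)-5-[(3R)-7-(benzyloxy)chroman-3-yl]-2-methoxyphenyl}-3-[2-(benzyloxy)-4,5-dimethoxyphenyl]chroman
Conditions: Et3SiH, BF3·OEt2, CH2Cl2, −78 to −30 °C
Reagents that add atoms: none
Why: Ionic hydrogenation of the mixed acetal, in which BF3 ionises the exocyclic C2–OEt bond and the silane reduces the cyclic oxocarbenium ion, should convert both C2 epimers into the same CH2 group at a temperature that spares the benzyl ethers and the C3 and C4 centres.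

Step 18
Reactants: 29 (3R,4S)-7-(benzyloxy)-4-{4-(benzyloxy)-5-[(3R)-7-(benzyloxy)chroman-3-yl]-2-methoxyphenyl}-3-[2-(benzyloxy)-4,5-dimethoxyphenyl]chroman
Product: 30 (3R,4S)-4-{4-hydroxy-5-[(3R)-7-hydroxychroman-3-yl]-2-methoxyphenyl}-3-(2-hydroxy-4,5-dimethoxyphenyl)chroman-7-ol
Conditions: H2 (1 atm), 10% Pd/C, EtOAc/MeOH, rt
Reagents that add atoms: none
Why: Catalytic hydrogenolysis cleaves the four aryl benzyl ethers and nothing else, since the chroman C–O bonds are not benzylic and no stereocentre carries a leaving group.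

**Compound list**

1 | 2-hydroxy-4-methoxybenzaldehyde | COc1ccc(C=O)c(O)c1 | starting material
2 | 5-bromo-2-hydroxy-4-methoxybenzaldehyde | COc1cc(O)c(C=O)cc1Br | intermediate
3 | 2-(benzyloxy)-5-bromo-4-methoxybenzaldehyde | COc1cc(OCc2ccccc2)c(C=O)cc1Br | intermediate
4 | N-{2-[2-(benzyloxy)-5-bromo-4-methoxyphenyl]-1-tosylethenyl}formamide (potassium salt in the flask) | COc1cc(OCc2ccccc2)c(C=C(NC=O)S(=O)(=O)c2ccc(C)cc2)cc1Br | intermediate (not isolated)
5 | [2-(benzyloxy)-5-bromo-4-methoxyphenyl]acetonitrile | COc1cc(OCc2ccccc2)c(CC#N)cc1Br | intermediate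
6 | [2-(benzyloxy)-5-bromo-4-methoxyphenyl]acetic acid | COc1cc(OCc2ccccc2)c(CC(=O)O)cc1Br | intermediate
7 | (4R)-4-benzyl-1,3-oxazolidin-2-one | O=C1N[C@H](Cc2ccccc2)CO1 | starting material
8 | [2-(benzyloxy)-5-bromo-4-methoxyphenyl]acetic pivalic anhydride | COc1cc(OCc2ccccc2)c(CC(=O)OC(=O)C(C)(C)C)cc1Br | intermediate (not isolated)
9 | (4R)-4-benzyl-3-{[2-(benzyloxy)-5-bromo-4-methoxyphenyl]acetyl}-1,3-oxazolidin-2-one | COc1cc(OCc2ccccc2)c(CC(=O)N2[C@H](Cc3ccccc3)COC2=O)cc1Br | intermediate
10 | 4-(benzyloxy)-2-hydroxybenzaldehyde | O=Cc1ccc(OCc2ccccc2)cc1O | starting material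
11 | 4-(benzyloxy)-2-(methoxymethoxy)benzaldehyde | COCOc1cc(OCc2ccccc2)ccc1C=O | intermediate
12 | [4-(benzyloxy)-2-(methoxymethoxy)phenyl]methanol | COCOc1cc(OCc2ccccc2)ccc1CO | intermediate
13 | 4-(benzyloxy)-1-(bromomethyl)-2-(methoxymethoxy)benzene | COCOc1cc(OCc2ccccc2)ccc1CBr | intermediate
14 | sodium (Z)-enolate of imide 9 | COc1cc(OCc2ccccc2)c(/C=C(\[O-])N2[C@H](Cc3ccccc3)COC2=O)cc1Br.[Na+] | intermediate (not isolated)
15 | (4R)-4-benzyl-3-{(2R)-2-[2-(benzyloxy)-5-bromo-4-methoxyphenyl]-3-[4-(benzyloxy)-2-(methoxymethoxy)phenyl]propanoyl}-1,3-oxazolidin-2-one | COCOc1cc(OCc2ccccc2)ccc1C[C@H](c1cc(Br)c(OC)cc1OCc1ccccc1)C(=O)N1[C@H](Cc2ccccc2)COC1=O | intermediate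
16 | (2R)-2-[2-(benzyloxy)-5-bromo-4-methoxyphenyl]-3-[4-(benzyloxy)-2-(methoxymethoxy)phenyl]propan-1-ol | COCOc1cc(OCc2ccccc2)ccc1C[C@H](c1cc(Br)c(OC)cc1OCc1ccccc1)CO | intermediate (not isolated)
17 | 5-(benzyloxy)-2-{(2R)-2-[2-(benzyloxy)-5-bromo-4-methoxyphenyl]-3-hydroxypropyl}phenol | Oc1cc(OCc2ccccc2)ccc1C[C@H](c1cc(Br)c(OC)cc1OCc1ccccc1)CO | intermediate
18 | (3R)-7-(benzyloxy)-3-[2-(benzyloxy)-5-bromo-4-methoxyphenyl]chroman | COc1cc(OCc2ccccc2)c([C@@H]2COc3cc(OCc4ccccc4)ccc3C2)cc1Br | intermediate
19 | sodium 5-(benzyloxy)-2-formylphenolate | [Na+].[O-]c1cc(OCc2ccccc2)ccc1C=O | intermediate (not isolated)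
20 | {4-(benzyloxy)-5-[(3R)-7-(benzyloxy)chroman-3-yl]-2-methoxyphenyl}lithium | [Li]c1cc([C@@H]2COc3cc(OCc4ccccc4)ccc3C2)c(OCc2ccccc2)cc1OC | intermediate (not isolated)
21 | [4-(benzyloxy)-2-hydroxyphenyl]{4-(benzyloxy)-5-[(3R)-7-(benzyloxy)chroman-3-yl]-2-methoxyphenyl}methanol (both carbinol epimers) | OC(c1ccc(OCc2ccccc2)cc1O)c1cc([C@@H]2COc3cc(OCc4ccccc4)ccc3C2)c(OCc2ccccc2)cc1OC | intermediate
22 | 3,4-dimethoxyphenol | COc1ccc(O)cc1OC | starting material
23 | 4-(benzyloxy)-1,2-dimethoxybenzene | COc1ccc(OCc2ccccc2)cc1OC | intermediate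
24 | 1-(benzyloxy)-2-bromo-4,5-dimethoxybenzene | COc1cc(Br)c(OCc2ccccc2)cc1OC | intermediate
25 | (E)-2-(2-ethoxyvinyl)-4,4,5,5-tetramethyl-1,3,2-dioxaborolane | CCO/C=C/B1OC(C)(C)C(C)(C)O1 | starting material
26 | (E)-1-(benzyloxy)-2-(2-ethoxyvinyl)-4,5-dimethoxybenzene | CCO/C=C/c1cc(OC)c(OC)cc1OCc1ccccc1 | intermediate
27 | (6E)-3-(benzyloxy)-6-({4-(benzyloxy)-5-[(3R)-7-(benzyloxy)chroman-3-yl]-2-methoxyphenyl}methylidene)cyclohexa-2,4-dien-1-one | O=C1C=C(OCc2ccccc2)C=C/C1=C\c1cc([C@@H]2COc3cc(OCc4ccccc4)ccc3C2)c(OCc2ccccc2)cc1OC | intermediate (not isolated)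
28 | (3R,4S)-7-(benzyloxy)-4-{4-(benzyloxy)-5-[(3R)-7-(benzyloxy)chroman-3-yl]-2-methoxyphenyl}-3-[2-(benzyloxy)-4,5-dimethoxyphenyl]-2-ethoxychroman (C2 epimers; 3,4-trans) | COc1cc(OCc5ccccc5)c([C@@H]2C(OCC)Oc3cc(OCc5ccccc5)ccc3[C@H]2c2cc([C@@H]3COc4cc(OCc5ccccc5)ccc4C3)c(OCc5ccccc5)cc2OC)cc1OC | intermediate
29 | (3R,4S)-7-(benzyloxy)-4-{4-(benzyloxy)-5-[(3R)-7-(benzyloxy)chroman-3-yl]-2-methoxyphenyl}-3-[2-(benzyloxy)-4,5-dimethoxyphenyl]chroman | COc1cc(OCc5ccccc5)c([C@@H]2COc3cc(OCc5ccccc5)ccc3[C@H]2c2cc([C@@H]3COc4cc(OCc5ccccc5)ccc4C3)c(OCc5ccccc5)cc2OC)cc1OC | intermediate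
30 | (3R,4S)-4-{4-hydroxy-5-[(3R)-7-hydroxychroman-3-yl]-2-methoxyphenyl}-3-(2-hydroxy-4,5-dimethoxyphenyl)chroman-7-ol | COc1cc(O)c([C@@H]2COc3cc(O)ccc3[C@H]2c2cc([C@@H]3COc4cc(O)ccc4C3)c(O)cc2OC)cc1OC | target

**Step count and risk**

Total: 18 steps. Longest linear sequence: 12 steps (steps 1–5, 9–12, 16–18).

Steps most likely to fail:

1. Step 16. The phosphate may discriminate the two faces of the methide carbon poorly, because the doubly donor-stabilised cation can react as a loosely bound ion pair or through an uncatalysed background path. Fallback: the same partners 21 and 26 are combined with an achiral acid (diphenyl phosphate, toluene, 0 °C), giving up catalyst control. The E enol ether should still give trans adducts, namely 28 together with its diastereomer (3S,4R)-7-(benzyloxy)-4-{4-(benzyloxy)-5-[(3R)-7-(benzyloxy)chroman-3-yl]-2-methoxyphenyl}-3-[2-(benzyloxy)-4,5-dimethoxyphenyl]-2-ethoxychroman F1. The mixture is reduced as in step 17 to 29 and the (3S,4R) isomer of the tetrabenzyl chroman F2. Because the lower chroman is (R) in both, these are diastereomers, and they would be separated by preparative chromatography or crystallisation. This replaces asymmetric catalysis by an internal resolution and rejoins the route at 29.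

2. Step 12. The aryllithium may be lost to proton transfer, or may add only sluggishly to the electron-rich phenolate aldehyde, which would return debrominated chroman. Fallback: the hydroxyl is masked instead of deprotonated. Compound 10 is silylated (TBSCl, imidazole, DMF) to 4-(benzyloxy)-2-[(tert-butyldimethylsilyl)oxy]benzaldehyde F3. Aryllithium 20, made from 18 as before, adds to F3 to give the silyl-protected diarylmethanol F4; a silyl shift to the benzylic oxygen would be harmless. Bu4NF buffered with AcOH in THF then releases 21, where the route is rejoined.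

3. Step 17. The acetal may ionise along the wrong path: opening of the pyran ring at O1–C2 with reduction to an open-chain ether, loss of benzyl ethers under BF3, or loss of the C3 proton from the oxocarbenium ion. Fallback: hydride is kept away from the cation. Compound 28 is hydrolysed (aq. HCl, THF, rt) to the lactol (3R,4S)-7-(benzyloxy)-4-{4-(benzyloxy)-5-[(3R)-7-(benzyloxy)chroman-3-yl]-2-methoxyphenyl}-3-[2-(benzyloxy)-4,5-dimethoxyphenyl]chroman-2-ol F5, on which both ionisation modes converge and in which the trans arrangement is the thermodynamic one. NaBH4 (MeOH/THF, 0 °C) reduces its open hydroxy aldehyde form to the phenol–primary alcohol 5-(benzyloxy)-2-[(1S,2R)-1-{4-(benzyloxy)-5-[(3R)-7-(benzyloxy)chroman-3-yl]-2-methoxyphenyl}-2-[2-(benzyloxy)-4,5-dimethoxyphenyl]-3-hydroxypropyl]phenol F6. A Mitsunobu closure (PPh3, DIAD, THF), the reaction already used in step 11, re-forms the pyran ring and gives 29.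

**Further compounds**

F1 | step 16 | (3S,4R)-7-(benzyloxy)-4-{4-(benzyloxy)-5-[(3R)-7-(benzyloxy)chroman-3-yl]-2-methoxyphenyl}-3-[2-(benzyloxy)-4,5-dimethoxyphenyl]-2-ethoxychroman (C2 epimers) | COc1cc(OCc5ccccc5)c([C@H]2C(OCC)Oc3cc(OCc5ccccc5)ccc3[C@@H]2c2cc([C@@H]3COc4cc(OCc5ccccc5)ccc4C3)c(OCc5ccccc5)cc2OC)cc1OC
F2 | step 16 | (3S,4R)-7-(benzyloxy)-4-{4-(benzyloxy)-5-[(3R)-7-(benzyloxy)chroman-3-yl]-2-methoxyphenyl}-3-[2-(benzyloxy)-4,5-dimethoxyphenyl]chroman | COc1cc(OCc5ccccc5)c([C@H]2COc3cc(OCc5ccccc5)ccc3[C@@H]2c2cc([C@@H]3COc4cc(OCc5ccccc5)ccc4C3)c(OCc5ccccc5)cc2OC)cc1OC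
F3 | step 12 | 4-(benzyloxy)-2-[(tert-butyldimethylsilyl)oxy]benzaldehyde | CC(C)(C)[Si](C)(C)Oc1cc(OCc2ccccc2)ccc1C=O
F4 | step 12 | {4-(benzyloxy)-2-[(tert-butyldimethylsilyl)oxy]phenyl}{4-(benzyloxy)-5-[(3R)-7-(benzyloxy)chroman-3-yl]-2-methoxyphenyl}methanol (both carbinol epimers) | OC(c1ccc(OCc2ccccc2)cc1O[Si](C)(C)C(C)(C)C)c1cc([C@@H]2COc3cc(OCc4ccccc4)ccc3C2)c(OCc2ccccc2)cc1OC
F5 | step 17 | (3R,4S)-7-(benzyloxy)-4-{4-(benzyloxy)-5-[(3R)-7-(benzyloxy)chroman-3-yl]-2-methoxyphenyl}-3-[2-(benzyloxy)-4,5-dimethoxyphenyl]chroman-2-ol (C2 epimers) | COc1cc(OCc5ccccc5)c([C@@H]2C(O)Oc3cc(OCc5ccccc5)ccc3[C@H]2c2cc([C@@H]3COc4cc(OCc5ccccc5)ccc4C3)c(OCc5ccccc5)cc2OC)cc1OC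
F6 | step 17 | 5-(benzyloxy)-2-[(1S,2R)-1-{4-(benzyloxy)-5-[(3R)-7-(benzyloxy)chroman-3-yl]-2-methoxyphenyl}-2-[2-(benzyloxy)-4,5-dimethoxyphenyl]-3-hydroxypropyl]phenol | COc1cc(OCc5ccccc5)c([C@H](CO)[C@@H](c2ccc(OCc5ccccc5)cc2O)c2cc([C@@H]3COc4cc(OCc5ccccc5)ccc4C3)c(OCc5ccccc5)cc2OC)cc1OC
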